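## Structural features

The target 14 (C34H56O4) is 5,7-dihydroxy-2-pentacosyl-4H-chromen-4-one: a benzene ring (ring A: C4a, C5, C6, C7, C8, C8a) fused through the C4a–C8a bond to a 4-pyranone ring (O1, C2, C3, C4). An unbranched chain of 25 carbons sits on C2, hydroxyl groups sit on C5 and C7, and C3, C6 and C8 carry hydrogen. There is no stereocenter and no double bond whose configuration must be set, so the problem is one of connectivity only. Ring A has the phloroglucinol pattern: O1 on C8a and the hydroxyls on C5 and C7 are meta to one another and stand ortho, ortho and para to C4a, the carbon that holds the C4 carbonyl. The fragile points are the pyranone, a vinylogous ester open to nucleophiles at C2 and to bases at the chain CH2 attached to C2, and the electron-rich positions C6 and C8 of the free diphenol. The real difficulty lies in forming the C3–C4 bond on the methyl side of an unsymmetrical long-chain methyl ketone and in handling waxy, sparingly soluble C25-chain intermediates, not in skeletal complexity. The key step uses the one-to-one match between C8a, C5 and C7 and the three C–F carbons of a symmetrical 2,4,6-trifluorobenzoyl group, all activated for SNAr by the carbonyl on C4a: one ortho fluorine is replaced by O1 in the ring closure, and the fluorines at C5 and C7 are kept as latent hydroxyl groups.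

## Logic of the disconnections

14 to 13. The bonds concerned are the two benzylic O–CH2 bonds on the C5 and C7 oxygens of 13. Oxygen has to be introduced as a neutral ether, because a phenoxide formed in the first exchange would stop the second. The gain is that both hydroxyls become the same masked group, removable in one operation. The demand on the forward step is a cleavage that leaves C2=C3 alone and does not let benzyl cations attack C6 or C8.

13 to 9 and two equivalents of 10. The aryl C5–O and C7–O bonds are cut and traced back to C–F bonds. Both carbons are ortho or para to the C4 carbonyl and meta to each other, so each is an SNAr position and the first alkoxy group does not donate directly into the second. This reduces the oxygenation of ring A to two fluorines that were already present in the arene building block, and both ether groups come from the same alcohol, of which two molecules are built in. The forward step demands that the alkoxide from 10 attack C7 and C5 in preference to C2 of the pyranone.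

9 to 5 and 6. The C3–C4 bond and the O1–C8a bond are cut, which opens the pyranone ring and separates the skeleton into the whole aliphatic part and the whole aromatic part. The cut is made here because C3 is the α-carbon of a methyl ketone and C4 an acyl carbon (a Claisen-type pairing), while O1–C8a is an enolate oxygen next to an activated C–F bond. One ring and two skeletal bonds are removed, and both fragments are simple. The forward step demands enolisation of 5 on the methyl side, C-acylation and not O-acylation, and a closure that cannot choose wrongly; the symmetry of 6 secures the last point.

5 to 1 and 2. The bond between the ketone methyl carbon (the future C3) and the carbonyl carbon (the future C2) is cut. This leads back to a natural even-numbered fatty acid, 1, and a one-carbon nucleophile, 2, with no chain-building needed. The forward step demands that addition stop at the ketone oxidation level.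

## Other disconnections considered

Alternative 1: The cut is at O1–C8a and C4a–C4, so that ring A enters as an aryne and the side arm as a C28 alkynoic acid. In the forward key step CsF would release 3,5-dimethoxybenzyne A4 from 3,5-dimethoxy-2-(trimethylsilyl)phenyl triflate A3. The carboxylate oxygen of octacos-2-ynoic acid A2 would add at the aryne carbon remote from the neighbouring methoxy group. The aryl anion formed beside that methoxy group would then attack the ester carbonyl, moving the acyl group from oxygen to carbon and giving the ortho-hydroxyaryl ynone A1.
- In its favour: all three ring-A oxygens are present from the start, their positions are fixed by the polarisation of the aryne, and the conditions are nearly neutral.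
- Against it here: no ring closes. A1 would still need a 6-endo closure of O1 onto C2, in competition with 5-exo closure, and then cleavage of two methyl ethers. A2 carries an odd-numbered chain and would have to be built from 1 in about four operations (reduction, reoxidation to the aldehyde level, one-carbon alkyne homologation, carboxylation). A3 needs several steps of its own. The conjugated alkyne of A2 is itself a partner for the aryne, and simple protonation of the aryl anion competes with acyl transfer.
- Comparison: on structure, both plans map ring A onto a simple arene. Alternative 1 is the better on one point: no oxygen has to be introduced later on a base-sensitive pyranone and no enolate regiochemistry arises. On mechanism, the chosen enolate acylation and SNAr closure are easier to predict than the partition of an aryne adduct. On step economy, alternative 1 needs roughly twice as many operations.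

Alternative 2: The cut runs through ring A itself (C5–C6, C7–C8 and C4a–C5), leaving a 4-pyranone that carries the chain and a two-carbon alkyne. In the forward key step, irradiation of 2-(2-diazoacetyl)-6-pentacosyl-4H-pyran-4-one A6, made from the acid A8, would trigger a Wolff rearrangement to a ketene. [2+2] cycloaddition with ethoxyacetylene A7, four-electron opening of the cyclobutenone, six-electron electrocyclisation onto the pyranone double bond and tautomerisation would then give 7-ethoxy-5-hydroxy-2-pentacosylchromone A5.
- In its favour: the polarisation of A7 fixes the oxygen pattern, the C5 hydroxyl arrives free and distinct from the C7 ether, and three skeletal bonds form under neutral conditions.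
- Against it here: A8 is not a stock compound and needs its own Claisen-type assembly from a long-chain 1,3-diketone and an oxalate. A6 can only be reached by acylating a hazardous diazoalkane. The 4-pyranone chromophore competes for the light and has photochemistry of its own. An ethyl ether must still be cleaved at the end. The route also builds a benzene ring that can be bought.
- Comparison: on structure, the chosen plan buys ring A and alternative 2 constructs it. On mechanism, the pericyclic cascade gives regiocontrol equal to the symmetry argument of the chosen plan, and it is the better if the two phenols had to be differentiated, which the target does not require. On step economy, it is clearly longer.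

Alternative 3: The cut is at C3–C4 and O1–C2. In the forward key step the trivalent rhodium catalyst [Cp*RhCl2]2, with AgSbF6 and NaOAc, would metalate the formyl C–H of 2-hydroxy-4,6-dimethoxybenzaldehyde A10 under direction by the hydroxyl group. The acylrhodium species would take up the carbene derived from the sulfoxonium ylide A11 and form C3–C4 by migratory insertion. The resulting hydroxyaryl 1,3-diketone would close O1–C2 with loss of water to give 5,7-dimethoxy-2-pentacosylchromone A9.
- In its favour: the same C3–C4 bond is made as in the chosen plan, but from a carbon nucleophile with no regiochemical ambiguity. All ring-A oxygens come from a purchasable aldehyde, and A11 should be available from 1 in two steps.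
- Against it here: it needs a precious-metal catalyst. The formyl group of A10 is flanked by a methoxy and a hydroxyl group, and decarbonylation of the acylrhodium species competes. Two methyl ethers must be cleaved at the end, the one at C7 only under forcing boron trihalide conditions.
- Comparison: on structure, the two plans are close. On mechanism, alternative 3 is the better in the regiochemical security of C3 and in never exposing the pyranone to an alkoxide. The chosen plan is the better in cost, in the mildness of the final deprotection and in having no site selectivity at ring closure. On step economy the two are equal at about four steps.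

Key step: step 2

Remark: the target has no stereogenic element; in step 3 the fluoride at C7 is taken to be exchanged before that at C5, and the order has no bearing on the product.

## Route

Step 1
Reactants: 1 hexacosanoic acid; 2 methyllithium
Product: 5 heptacosan-2-one, via lithium hexacosanoate 3 (not isolated), via dilithium heptacosane-2,2-diolate 4 (not isolated)
Conditions: MeLi (2.3 equiv), THF, 0 °C → rt; poured into cold 1 M HCl
Reagents that add atoms: none
Why: The first equivalent of MeLi deprotonates the acid to 3 and the second adds to the carboxylate carbon to give the gem-diolate 4, which cannot collapse to the ketone while base is present and so resists a further addition; the inverse acidic quench then releases the methyl ketone (ketone synthesis from a carboxylic acid and an organolithium reagent), and no stereocenter is formed.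

Step 2
Reactants: 5 heptacosan-2-one; 6 2,4,6-trifluorobenzoyl chloride
Product: 9 5,7-difluoro-2-pentacosylchromone, via lithium heptacos-1-en-2-olate 7 (not isolated), via lithium (Z)-1-oxo-1-(2,4,6-trifluorophenyl)octacos-2-en-3-olate 8 (not isolated)
Conditions: LiN(SiMe3)2 (2.1 equiv), THF, −78 °C, 5 added to the base; 6 (1.0 equiv), −78 → 0 °C; then DMF, 80 °C
Reagents that add atoms: none
Why: LiN(SiMe3)2 removes a proton from the less hindered methyl group of 5 under kinetic control to give the terminal enolate 7, whose carbon attacks the acyl chloride 6 by addition–elimination (crossed Claisen-type C-acylation of a ketone enolate) and forms C3–C4. The second equivalent of base converts the more acidic 1,3-diketone at once into the chelated diketonate 8, which protects it from a second acylation and means that no enolate of the ketone is spent as a base. After DMF is added and the mixture is warmed, the oxygen on the chain-bearing carbon of 8 adds to the fluorine-bearing ring carbon ortho to the ketone, formally a 6-exo-trig attack on the C8a=C8 π bond, to give a Meisenheimer adduct stabilised by the C4 carbonyl and the remaining fluorines; loss of fluoride restores the arene and closes the pyranone ring through O1–C8a. The closest known reaction type is the one-pot chromone and 4-quinolone synthesis from ortho-fluorobenzoyl chlorides and ketone or β-ketoester enolates. No stereocenter is formed. Three selectivities are needed: methyl over methylene enolisation, secured by the bulky amide base at low temperature with the ketone added to the base; C- over O-acylation, secured by the lithium counter-ion in THF; and the site of closure, which cannot go wrong because the two ortho fluorines of 6 are equivalent by symmetry. Closure through oxygen and not through C3 follows from ring size, since attack by carbon would require a four-membered ring.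

Step 3
Reactants: 9 5,7-difluoro-2-pentacosylchromone; 10 benzyl alcohol
Product: 13 5,7-bis(benzyloxy)-2-pentacosylchromone, via sodium benzyloxide 11 (not isolated), via 7-(benzyloxy)-5-fluoro-2-pentacosylchromone 12 (not isolated)
Conditions: BnOH (4 equiv), NaH (2.5 equiv), THF, 0 °C → rt until H2 evolution ends; then 9, THF–DMF, 60 °C
Reagents that add atoms: benzyl alcohol (the second equivalent of 10, built in at C5; the first equivalent is counted among the reactants), OCc1ccccc1
Why: NaH converts part of 10 into the alkoxide 11 in THF before any DMF is present, and two equivalents of 11 then displace fluoride by addition–elimination (SNAr): the first at C7, para to the C4 carbonyl, to give 12, and the second at C5, ortho to it, to give 13, each Meisenheimer adduct placing its charge on the carbonyl oxygen. Because C5 and C7 are meta to each other the first benzyloxy group does not donate directly into the second reacting carbon, and the excess of free 10 buffers the alkoxide so that addition at C2 and deprotonation of the chain CH2 next to C2 should remain reversible side equilibria. No stereocenter is formed.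

Step 4
Reactants: 13 5,7-bis(benzyloxy)-2-pentacosylchromone
Product: 14 5,7-dihydroxy-2-pentacosylchromone (CNP0174425.0)
Conditions: BCl3 (6 equiv), C6HMe5 (6 equiv), CH2Cl2, −40 → 0 °C; then H2O
Reagents that add atoms: none
Why: BCl3 coordinates to the ether oxygens, that at C5 helped by chelation to C4=O, and the benzyl groups leave as cations that pentamethylbenzene traps (Lewis acid cleavage of aryl benzyl ethers with a non-basic cation scavenger), so that C6 and C8 of the electron-rich ring A should not be benzylated. The aryloxyboron chlorides, of no single composition, are hydrolysed on work-up; C2=C3 and the chain are untouched and no stereocenter is involved.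

## Compound list

1 | hexacosanoic acid | CCCCCCCCCCCCCCCCCCCCCCCCCC(=O)O | starting material
2 | methyllithium | [Li]C | starting material
3 | lithium hexacosanoate | CCCCCCCCCCCCCCCCCCCCCCCCCC(=O)[O-].[Li+] | intermediate
4 | dilithium heptacosane-2,2-diolate | CCCCCCCCCCCCCCCCCCCCCCCCCC(C)([O-])[O-].[Li+].[Li+] | intermediate
5 | heptacosan-2-one | CCCCCCCCCCCCCCCCCCCCCCCCCC(C)=O | intermediate
6 | 2,4,6-trifluorobenzoyl chloride | O=C(Cl)c1c(F)cc(F)cc1F | starting material
7 | lithium heptacos-1-en-2-olate | CCCCCCCCCCCCCCCCCCCCCCCCCC(=C)[O-].[Li+] | intermediate
8 | lithium (Z)-1-oxo-1-(2,4,6-trifluorophenyl)octacos-2-en-3-olate | CCCCCCCCCCCCCCCCCCCCCCCCC/C([O-])=C/C(=O)c1c(F)cc(F)cc1F.[Li+] | intermediate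
9 | 5,7-difluoro-2-pentacosylchromone (5,7-difluoro-2-pentacosyl-4H-chromen-4-one) | CCCCCCCCCCCCCCCCCCCCCCCCCc1cc(=O)c2c(F)cc(F)cc2o1 | intermediate
10 | benzyl alcohol | OCc1ccccc1 | starting material
11 | sodium benzyloxide | [Na+].[O-]Cc1ccccc1 | intermediate
12 | 7-(benzyloxy)-5-fluoro-2-pentacosylchromone | CCCCCCCCCCCCCCCCCCCCCCCCCc1cc(=O)c2c(F)cc(OCc3ccccc3)cc2o1 | intermediate
13 | 5,7-bis(benzyloxy)-2-pentacosylchromone | CCCCCCCCCCCCCCCCCCCCCCCCCc1cc(=O)c2c(OCc3ccccc3)cc(OCc3ccccc3)cc2o1 | intermediate
14 | 5,7-dihydroxy-2-pentacosylchromone (5,7-dihydroxy-2-pentacosyl-4H-chromen-4-one, CNP0174425.0) | CCCCCCCCCCCCCCCCCCCCCCCCCc1cc(=O)c2c(O)cc(O)cc2o1 | target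

## Step count and least certain steps

Total step count: 4. Longest linear sequence: 4 steps (1 → 5 → 9 → 13 → 14); 2, 6 and 10 enter as purchased materials, and 10 is used twice over in step 3.

Step 2 (key step). The most likely failure is loss of regiocontrol in the enolisation: the waxy ketone dissolves slowly at low temperature, so enolate and free ketone can exchange protons and some enolate forms on the methylene side, which would carry through to an isomeric pyranone. Acylation of the excess amide base by the acid chloride would lower conversion as well. The fallback sets out from 1 and returns at 9, and reverses the polarity of the Claisen step so that the only enolisable ketone has a single α-position. 1 would be converted with (COCl)2 and catalytic DMF in CH2Cl2 into hexacosanoyl chloride F1. The lithium enolate of purchased 1-(2,4,6-trifluorophenyl)ethanone F2 (LiN(SiMe3)2, 2 equiv, THF, −78 °C) would be C-acylated by F1 to give, after acidic work-up, 1-(2,4,6-trifluorophenyl)octacosane-1,3-dione F3. F3 would be isolated and closed to 9 with K2CO3 in DMF at 60 °C by the same SNAr. This forms C2–C3 in place of C3–C4, and step 1 and compound 5 are then not needed.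

Step 3. The alkoxide may add at C2 and open the pyranone ring. Deprotonation of the chain CH2 next to C2 would place negative charge in the ring system and slow the second exchange at C5, so that substitution stops halfway. The fallback sets out from 1 and returns at 13, bringing ring A in with its oxygens already in place. Purchased 1-[2,4-bis(benzyloxy)-6-hydroxyphenyl]ethanone F4 would be esterified with 1 (Steglich conditions: EDC·HCl, DMAP, CH2Cl2) to 2-acetyl-3,5-bis(benzyloxy)phenyl hexacosanoate F5. Baker–Venkataraman rearrangement with KOtBu in THF (0 °C → rt) would give 1-[2,4-bis(benzyloxy)-6-hydroxyphenyl]octacosane-1,3-dione F6. Cyclodehydration with catalytic TsOH in toluene at 80 °C would give 13.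

Step 1. Over-addition is the main risk: if the gem-diolate collapses to the ketone while MeLi is still present, for instance during the quench, a third methyl group is taken up. The poorly soluble lithium carboxylate may also react slowly and incompletely. The fallback sets out from 1 and returns at 5. Activation of 1 with 1,1'-carbonyldiimidazole in THF would give 1-(1H-imidazol-1-yl)hexacosan-1-one F7, used without isolation. Reaction of F7 with MeNH(OMe)·HCl would give N-methoxy-N-methylhexacosanamide F8. MeMgBr in THF at 0 °C would give 5, because the chelated magnesium adduct holds until work-up (Weinreb ketone synthesis).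

Step 4. Benzyl cations may be transferred to C6 or C8 if trapping is slower than ring attack. The ether at C7 may also be cleaved incompletely at the low temperatures needed, where the waxy substrate is barely soluble. The fallback sets out from 13 and returns at 14: hydrogenolysis with H2 (1 atm) over Pd/C (palladium on carbon) in THF–EtOAc at 40 °C, stopped after uptake of two equivalents of hydrogen to spare C2=C3. It changes the mechanism from Lewis acid ionisation to reductive cleavage at a metal surface and makes no new compound (none F0).

## Further compounds

F1 | step 2 | hexacosanoyl chloride | CCCCCCCCCCCCCCCCCCCCCCCCCC(=O)Cl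
F2 | step 2 | 1-(2,4,6-trifluorophenyl)ethanone | CC(=O)c1c(F)cc(F)cc1F
F3 | step 2 | 1-(2,4,6-trifluorophenyl)octacosane-1,3-dione | CCCCCCCCCCCCCCCCCCCCCCCCCC(=O)CC(=O)c1c(F)cc(F)cc1F
F4 | step 3 | 1-[2,4-bis(benzyloxy)-6-hydroxyphenyl]ethanone | CC(=O)c1c(O)cc(OCc2ccccc2)cc1OCc1ccccc1
F5 | step 3 | 2-acetyl-3,5-bis(benzyloxy)phenyl hexacosanoate | CCCCCCCCCCCCCCCCCCCCCCCCCC(=O)Oc1cc(OCc2ccccc2)cc(OCc2ccccc2)c1C(C)=O
F6 | step 3 | 1-[2,4-bis(benzyloxy)-6-hydroxyphenyl]octacosane-1,3-dione | CCCCCCCCCCCCCCCCCCCCCCCCCC(=O)CC(=O)c1c(O)cc(OCc2ccccc2)cc1OCc1ccccc1
F7 | step 1 | 1-(1H-imidazol-1-yl)hexacosan-1-one | CCCCCCCCCCCCCCCCCCCCCCCCCC(=O)n1ccnc1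
F8 | step 1 | N-methoxy-N-methylhexacosanamide | CCCCCCCCCCCCCCCCCCCCCCCCCC(=O)N(C)OC
F0 | step 4 | none | none
A1 | alternative 1 | 1-(2-hydroxy-4,6-dimethoxyphenyl)octacos-2-yn-1-one | CCCCCCCCCCCCCCCCCCCCCCCCCC#CC(=O)c1c(O)cc(OC)cc1OC
A2 | alternative 1 | octacos-2-ynoic acid | CCCCCCCCCCCCCCCCCCCCCCCCCC#CC(=O)O
A3 | alternative 1 | 3,5-dimethoxy-2-(trimethylsilyl)phenyl trifluoromethanesulfonate | COc1cc(OC)c([Si](C)(C)C)c(OS(=O)(=O)C(F)(F)F)c1
A4 | alternative 1 | 3,5-dimethoxybenzyne (1,2-didehydro-3,5-dimethoxybenzene) | COC1=CC(OC)=CC#C1
A5 | alternative 2 | 7-ethoxy-5-hydroxy-2-pentacosylchromone | CCCCCCCCCCCCCCCCCCCCCCCCCc1cc(=O)c2c(O)cc(OCC)cc2o1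
A6 | alternative 2 | 2-(2-diazoacetyl)-6-pentacosyl-4H-pyran-4-one | CCCCCCCCCCCCCCCCCCCCCCCCCc1cc(=O)cc(C(=O)C=[N+]=[N-])o1
A7 | alternative 2 | ethoxyacetylene (ethoxyethyne) | CCOC#C
A8 | alternative 2 | 4-oxo-6-pentacosyl-4H-pyran-2-carboxylic acid | CCCCCCCCCCCCCCCCCCCCCCCCCc1cc(=O)cc(C(=O)O)o1
A9 | alternative 3 | 5,7-dimethoxy-2-pentacosylchromone | CCCCCCCCCCCCCCCCCCCCCCCCCc1cc(=O)c2c(OC)cc(OC)cc2o1
A10 | alternative 3 | 2-hydroxy-4,6-dimethoxybenzaldehyde | COc1cc(O)c(C=O)c(OC)c1
A11 | alternative 3 | 1-[dimethyl(oxo)-λ6-sulfanylidene]heptacosan-2-one | CCCCCCCCCCCCCCCCCCCCCCCCCC(=O)C=S(C)(C)=O
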